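The route cuts the bond between benzylic C1 of the heptanone chain and the ipso carbon of guaiacyl ring B, together with its twin, C7 to ring A. It exploits two features: rings A and B are identical, and C1 is the beta carbon of the C3 ketone. One palladium-catalysed three-component Heck reaction joins two molecules of 4-iodo-2-methoxyphenol to hepta-1,6-dien-3-ol. Arylation at C1 triggers a hydride relay that turns the C3 carbinol into the ketone, and arylation at C7 leaves a C6=C7 styrene. The precursor is therefore an aryl-free, carbonyl-free C7 dienol. Hydrogenation completes a protecting-group-free route of three steps.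

Key step: step 2

Remark: the target has no stereocentre. The chain is numbered C1 (benzylic, on ring B) through C3 (carbonyl) to C7 (benzylic, on ring A). Compound 3 is used as the racemate because its only stereocentre is erased in step 2.

Step 1
Reactants: 1 pent-4-enal; 2 vinylmagnesium bromide
Product: 3 (±)-hepta-1,6-dien-3-ol
Conditions: 2 (1.2 equiv, 1.0 M in THF), THF, −78 °C to 0 °C; then sat. aq NH4Cl
Reagents that add atoms: none
Why: Grignard 1,2-addition of a vinyl nucleophile to an aliphatic aldehyde is reliable at low temperature, and the new C3 stereocentre forms as a racemate, which is harmless because C3 becomes the carbonyl carbon in step 2.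

Step 2
Reactants: 3 (±)-hepta-1,6-dien-3-ol; 4 4-iodo-2-methoxyphenol (two molecules enter the product)
Product: 6 (E)-1,7-bis(4-hydroxy-3-methoxyphenyl)hept-6-en-3-one, via monoaryl heptenone 5 (not isolated)
Conditions: 4 (2.3 equiv), Pd(OAc)2 (5 mol %), n-Bu4NCl (2 equiv), NaHCO3 (5 equiv), DMF, 50 °C, then 90 °C
Reagents that add atoms: none
Why: Zerovalent palladium, formed in the flask from Pd(OAc)2, inserts into the carbon–iodine bond of 4, the arylpalladium iodide adds syn across C1=C2 of 3 with ring B going to the terminal C1, and beta-hydride elimination toward the carbinol hydrogen at C3 followed by tautomerization gives ketone 5; a second cycle places ring A on the terminal C7 of the remaining alkene and eliminates a benzylic hydrogen to give the conjugated styrene 6. The closest known reaction types are the Mizoroki–Heck arylation of secondary allylic alcohols to beta-aryl ketones under ligand-free tetraalkylammonium chloride conditions and the Mizoroki–Heck arylation of terminal alkenes, run here as a twofold coupling in one flask. No ring is closed and no stereocentre is made: the racemic C3 centre of 3 is erased, and the E geometry of C6=C7 follows from syn insertion and syn elimination through the less crowded rotamer. The step needs terminal rather than internal arylation at both alkenes, which the neutral halide-bound pathway (chloride present, no silver salt, no chelating phosphine) should secure on steric grounds, and elimination toward C3 rather than C1, which the weak, hydridic carbinol C–H bond and the irreversible tautomerization should secure. The order of the two arylations and the final position of the surviving double bond after any palladium hydride migration do not matter, because all such isomers have the same carbon skeleton and converge on 7 in step 3. NaHCO3 takes up the hydrogen iodide but should leave the guaiacol hydroxyl groups largely un-ionized, so the free phenols should not interfere.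

Step 3
Reactants: 6 (E)-1,7-bis(4-hydroxy-3-methoxyphenyl)hept-6-en-3-one
Product: 7 1,7-bis(4-hydroxy-3-methoxyphenyl)heptan-3-one
Conditions: H2 (1 atm), Pd/C (10 wt %), EtOAc–EtOH, rt
Reagents that add atoms: none
Why: Heterogeneous catalytic hydrogenation should saturate the styrenyl alkene, and any positional isomer of it, much faster than it touches the non-benzylic dialkyl ketone, the phenols or the aryl methyl ethers, so all olefin isomers from step 2 should funnel into 7.

Compound list
1 | pent-4-enal | C=CCCC=O | starting material
2 | vinylmagnesium bromide | C=C[Mg]Br | starting material
3 | (±)-hepta-1,6-dien-3-ol (racemic) | C=CCCC(O)C=C | intermediate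
4 | 4-iodo-2-methoxyphenol | COc1cc(I)ccc1O | starting material
5 | 1-(4-hydroxy-3-methoxyphenyl)hept-6-en-3-one | C=CCCC(=O)CCc1ccc(O)c(OC)c1 | intermediate
6 | (E)-1,7-bis(4-hydroxy-3-methoxyphenyl)hept-6-en-3-one | COc1cc(/C=C/CCC(=O)CCc2ccc(O)c(OC)c2)ccc1O | intermediate
7 | 1,7-bis(4-hydroxy-3-methoxyphenyl)heptan-3-one | COc1cc(CCCCC(=O)CCc2ccc(O)c(OC)c2)ccc1O | target

Total step count: 3. Longest linear sequence: 3 steps (1 to 3 to 6 to 7).

Steps most likely to fail

1. Step 2.
- **Risk:** The unactivated alkene may be arylated at the internal carbon C6 instead of C7. Palladium hydride may move that alkene along the chain before it is arylated. Beta-hydride elimination may run toward C1 instead of C3.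
- **Fallback:** It sets out from 4 and comes back at 7, and it forms the two aryl–carbon bonds one at a time without any Heck reaction.
- Commercial ethyl pent-4-enoate (C=CCCC(=O)OCC) is hydroborated with 9-BBN-H (THF, rt) to ethyl 5-(9-borabicyclo[3.3.1]nonan-9-yl)pentanoate F1.
- F1 is coupled in the same flask with 4 (B-alkyl Suzuki–Miyaura coupling, PdCl2(dppf), K3PO4, DMF–H2O, 50 °C) to ethyl 5-(4-hydroxy-3-methoxyphenyl)pentanoate F2. This sets the C7–ring A bond with strict anti-Markovnikov control.
- Kulinkovich cyclopropanation (EtMgBr, 4.5 equiv, Ti(OiPr)4, THF, 0 °C to rt, the first equivalent being spent on the phenol) should give 1-[4-(4-hydroxy-3-methoxyphenyl)butyl]cyclopropan-1-ol F3.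
- Palladium-catalysed ring-opening arylation of F3 with 4 (Pd(OAc)2, XPhos, Cs2CO3, toluene, 80 °C) runs through a palladium homoenolate. It forms the C1–ring B bond and unveils the C3 ketone at once, so it should give 7 without any alkene to reduce.

2. Step 3.
- **Risk:** Iodide or ammonium salts carried over from step 2 may poison the palladium surface and stall hydrogen uptake. Forcing the reaction may then slowly reduce the C3 ketone.
- **Fallback:** It sets out from 6 and comes back at 7. It is a metal-free reduction with diimide, generated in the flask from dipotassium azodicarboxylate (KO2CN=NCO2K) and AcOH in MeOH at rt. Diimide transfers hydrogen to the carbon–carbon double bond in a concerted way and should leave the ketone, phenols and ethers alone. No compound outside the list is made (F0).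

3. Step 1.
- **Risk:** Aldehyde 1 may enolize and self-condense under the basic Grignard reagent, and the volatile alcohol may be lost during concentration.
- **Fallback:** It sets out from 1 and comes back at 3. It is a Nozaki–Hiyama–Kishi reaction of 1 with vinyl bromide (C=CBr; CrCl2 (4 equiv), NiCl2 (1 mol %), DMF, rt), in which a non-basic vinylchromium species adds to the aldehyde without enolization. No compound outside the list is made (F0).

Further compounds
F1 | step 2 | ethyl 5-(9-borabicyclo[3.3.1]nonan-9-yl)pentanoate | CCOC(=O)CCCCB1C2CCCC1CCC2
F2 | step 2 | ethyl 5-(4-hydroxy-3-methoxyphenyl)pentanoate | CCOC(=O)CCCCc1ccc(O)c(OC)c1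
F3 | step 2 | 1-[4-(4-hydroxy-3-methoxyphenyl)butyl]cyclopropan-1-ol | COc1cc(CCCCC2(O)CC2)ccc1O
F0 | step 3 | none | none
F0 | step 1 | none | none
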